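**Retrosynthetic overview**
1. No ring is formed. The arene is bought as C2-symmetric 2,6-dimethylhydroquinone, so functionalising either methyl gives the 2,6-pattern. The last step is a global desilylation.
2. C3'–C4' comes from an Ag–Ni-electrocatalytic decarboxylative alkenylation of acid 12 (as its NHPI ester) with (E)-alkenyl iodide 18.
3. C7'–C8' and C7'–CH3 both come from the 1,1-dibromoalkene 8. A new trans-selective electroreductive decarboxylative mono-alkylation with acid 4 is followed by a stereoretentive Negishi methylation.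
4. The C5' stereocentre is C2 of dimethyl L-malate. Malate C1 becomes C6', C3 becomes C4', and C4 is lost as CO2.
5. Acid 4 comes from (E)-geranylacetone by SeO2 oxidation, silylation and haloform cleavage. Iodide 18 comes from benzylic photobromination, propynylation and hydrozirconation–iodination.

Assumption: the SMILES is taken as drawn, i.e. (5'S) with all four chain olefins E. Primed locants number the side chain from the benzylic carbon C1' to the CH2OH carbon C16'. TBS = tert-butyldimethylsilyl and NHPI = N-hydroxyphthalimide.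

**Route**

Step 1
Reactants: 1 (E)-geranylacetone
Product: 2 (5E,9E)-11-hydroxy-6,10-dimethylundeca-5,9-dien-2-one
Conditions: SeO2 (10 mol %), salicylic acid (10 mol %), t-BuOOH (2 equiv), CH2Cl2, 0 °C to rt, stopped at about 70 % conversion
Reagents that add atoms: selenium dioxide (O=[Se]=O, O-transfer catalyst); tert-butyl hydroperoxide (CC(C)(C)OO, terminal O source)
Why: Catalytic SeO2/TBHP allylic hydroxylation (ene reaction then [2,3]-shift) attacks the more nucleophilic terminal gem-dimethyl olefin at its (E)-methyl group and gives the (E)-allylic alcohol, while the methyl ketone is inert to catalytic SeO2 at rt.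

Step 2
Reactants: 2 (5E,9E)-11-hydroxy-6,10-dimethylundeca-5,9-dien-2-one
Product: 3 (5E,9E)-11-(tert-butyldimethylsilyloxy)-6,10-dimethylundeca-5,9-dien-2-one
Conditions: TBSCl, imidazole, CH2Cl2, 0 °C to rt
Reagents that add atoms: tert-butyldimethylsilyl chloride (CC(C)(C)[Si](C)(C)Cl)
Why: Standard imidazole-promoted silylation masks the only oxidisable and protic group before the hypobromite, Ni and Zn chemistry.

Step 3
Reactants: 3 (5E,9E)-11-(tert-butyldimethylsilyloxy)-6,10-dimethylundeca-5,9-dien-2-one
Product: 4 (4E,8E)-10-(tert-butyldimethylsilyloxy)-5,9-dimethyldeca-4,8-dienoic acid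
Conditions: Br2, NaOH, H2O/1,4-dioxane, 0 °C; then 1 M HCl to pH 3–4, 0 °C
Reagents that add atoms: sodium hydroxide ([Na+].[OH-])
Why: In this haloform degradation, strongly basic hypobromite tribrominates only the CH3CO terminus and hydroxide expels CBr3, whereas OBr− is too weak an electrophile for the trisubstituted olefins and the primary TBS ether tolerates cold aqueous base.

Step 4
Reactants: 5 dimethyl (S)-malate
Product: 6 dimethyl (S)-2-(tert-butyldimethylsilyloxy)butanedioate
Conditions: TBSCl, imidazole, DMF, rt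
Reagents that add atoms: tert-butyldimethylsilyl chloride (CC(C)(C)[Si](C)(C)Cl)
Why: O-silylation breaks no bond at the purchased (S)-carbinol carbon, which is carried unchanged to become C5'.

Step 5
Reactants: 6 dimethyl (S)-2-(tert-butyldimethylsilyloxy)butanedioate
Product: 7 methyl (S)-3-(tert-butyldimethylsilyloxy)-4-oxobutanoate
Conditions: DIBAL-H (1.05 equiv), CH2Cl2, −78 °C; aqueous work-up
Reagents that add atoms: none
Why: This is a regioselective partial ester reduction, because the α-silyloxy ester is the more electrophilic carbonyl and its aluminium hemiacetal persists at −78 °C, and the base-free conditions leave the α-stereocentre unepimerised.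

Step 6
Reactants: 7 methyl (S)-3-(tert-butyldimethylsilyloxy)-4-oxobutanoate
Product: 8 methyl (S)-5,5-dibromo-3-(tert-butyldimethylsilyloxy)pent-4-enoate
Conditions: CBr4, PPh3, Zn dust, CH2Cl2, 0 °C to rt
Reagents that add atoms: carbon tetrabromide (BrC(Br)(Br)Br)
Why: The Ramirez dibromo-olefination (first Corey–Fuchs stage) in its neutral Zn-modified form converts the aldehyde without epimerisation or β-elimination of the silyloxy group.

Step 7
Reactants: 4 (4E,8E)-10-(tert-butyldimethylsilyloxy)-5,9-dimethyldeca-4,8-dienoic acid; 8 methyl (S)-5,5-dibromo-3-(tert-butyldimethylsilyloxy)pent-4-enoate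
Product: 10 methyl (3S,4Z,8E,12E)-5-bromo-3,14-bis(tert-butyldimethylsilyloxy)-9,13-dimethyltetradeca-4,8,12-trienoate, via chain NHPI ester 9 (not isolated)
Conditions: NHPI, DIC, DMAP (cat.), CH2Cl2, rt, filter and concentrate; then 8 (2 equiv), NiCl2·6H2O/2,2'-bipyridine (20 mol %), AgNO3 (0.3 equiv, electrode modifier), DMF, undivided cell, (+)Mg/(−)RVC, constant current, about 3 F/mol, rt
Reagents that add atoms: none
Why: Proposed new method: cathodically generated (bpy)Ni(0/I) should insert only into the less hindered C–Br bond trans to the branched C5' carbon of 8 (the steric bias that makes Pd(0) mono-couple 1,1-dibromoalkenes trans-selectively), the resulting (Z)-α-bromoalkenyl-Ni(II) captures the primary radical released from 9 by reductive fragmentation (loss of CO2 and phthalimide anion) and reductively eliminates from Ni(III) with retention, and the remaining C–Br, now trisubstituted and cis to C5', is too hindered to react again, so the step forges C7'–C8' and fixes the olefin geometry without touching the malate stereocentre; the closest known reaction types are Ag–Ni-electrocatalytic decarboxylative alkenylation of redox-active esters with simple alkenyl halides and Pd-catalysed trans-selective Negishi mono-alkylation of 1,1-dibromoalkenes.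

Step 8
Reactants: 10 methyl (3S,4Z,8E,12E)-5-bromo-3,14-bis(tert-butyldimethylsilyloxy)-9,13-dimethyltetradeca-4,8,12-trienoate
Product: 11 methyl (3S,4E,8E,12E)-3,14-bis(tert-butyldimethylsilyloxy)-5,9,13-trimethyltetradeca-4,8,12-trienoate
Conditions: Me2Zn, Pd(Pt-Bu3)2 (3 mol %), THF, 0 °C to rt
Reagents that add atoms: dimethylzinc (C[Zn]C)
Why: Stereoretentive Negishi methylation of the hindered (Z)-alkenyl bromide places CH3 cis to C5' and so gives the (E)-trisubstituted olefin, and Me2Zn leaves the ester and silyl ethers alone.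

Step 9
Reactants: 11 methyl (3S,4E,8E,12E)-3,14-bis(tert-butyldimethylsilyloxy)-5,9,13-trimethyltetradeca-4,8,12-trienoate
Product: 12 (3S,4E,8E,12E)-3,14-bis(tert-butyldimethylsilyloxy)-5,9,13-trimethyltetradeca-4,8,12-trienoic acid
Conditions: LiOH, THF/MeOH/H2O, 0 °C to rt; then 1 M HCl to pH 4, 0 °C
Reagents that add atoms: lithium hydroxide ([Li+].[OH-])
Why: BAc2 saponification of the unhindered methyl ester is faster than E1cB loss of the β-silyloxy group at or below rt, and both TBS ethers are base-stable.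

Step 10
Reactants: 13 2,6-dimethylbenzene-1,4-diol
Product: 14 1,4-bis(tert-butyldimethylsilyloxy)-2,6-dimethylbenzene
Conditions: TBSCl (2.5 equiv), imidazole, DMF, rt to 40 °C
Reagents that add atoms: tert-butyldimethylsilyl chloride (CC(C)(C)[Si](C)(C)Cl)
Why: Bis-silylation blocks hydroquinone oxidation and uses the same fluoride-labile group as the rest of the molecule.

Step 11
Reactants: 14 1,4-bis(tert-butyldimethylsilyloxy)-2,6-dimethylbenzene
Product: 15 2-(bromomethyl)-1,4-bis(tert-butyldimethylsilyloxy)-6-methylbenzene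
Conditions: NBS (1.0 equiv), white LED, PhCF3, reflux
Reagents that add atoms: N-bromosuccinimide (O=C1CCC(=O)N1Br)
Why: In this Wohl–Ziegler photobromination in a non-polar solvent the two methyl groups are symmetry-equivalent, so mono-bromination gives a single regioisomer, and the ring C–H positions are shielded by OTBS and methyl.

Step 12
Reactants: 15 2-(bromomethyl)-1,4-bis(tert-butyldimethylsilyloxy)-6-methylbenzene
Product: 16 2-(but-2-yn-1-yl)-1,4-bis(tert-butyldimethylsilyloxy)-6-methylbenzene
Conditions: 1-propynylmagnesium bromide, CuI (10 mol %), THF, 0 °C to rt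
Reagents that add atoms: 1-propynylmagnesium bromide (CC#C[Mg]Br)
Why: Cu-catalysed SN2 alkynylation of a primary benzylic bromide has no SN2' or allene pathway.

Step 13
Reactants: 16 2-(but-2-yn-1-yl)-1,4-bis(tert-butyldimethylsilyloxy)-6-methylbenzene
Product: 18 2-[(2E)-3-iodobut-2-en-1-yl]-1,4-bis(tert-butyldimethylsilyloxy)-6-methylbenzene, via alkenylzirconocene chloride 17 (not isolated)
Conditions: Cp2ZrHCl (1.6 equiv), THF, rt to 40 °C; then I2, −20 °C
Reagents that add atoms: iodine (II)
Why: Schwartz hydrozirconation adds H–Zr syn and, after equilibration with excess reagent, places Zr on the less hindered methyl-bearing carbon, and iodinolysis with retention then gives the (E)-iodide with I trans to CH2Ar.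

Step 14
Reactants: 12 (3S,4E,8E,12E)-3,14-bis(tert-butyldimethylsilyloxy)-5,9,13-trimethyltetradeca-4,8,12-trienoic acid; 18 2-[(2E)-3-iodobut-2-en-1-yl]-1,4-bis(tert-butyldimethylsilyloxy)-6-methylbenzene
Product: 20 tetra-TBS ether of the target, via linchpin NHPI ester 19 (not isolated)
Conditions: 12 (1.3 equiv), NHPI, DIC, CH2Cl2, rt, filter and concentrate; then 18, NiCl2·6H2O/2,2'-bipyridine (20 mol %), AgNO3 (0.3 equiv, electrode modifier), DMF, undivided cell, (+)Mg/(−)RVC, constant current, about 3 F/mol, rt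
Reagents that add atoms: none
Why: In this Ag–Ni-electrocatalytic decarboxylative alkenylation (redox-active ester/alkenyl iodide cross-electrophile coupling) the primary C4' radical is captured by the alkenyl-Ni(II) species with retention of the (E)-geometry of 18, and C5' lies β to the radical so its configuration is not involved.

Step 15
Reactants: 20 tetra-TBS ether of the target
Product: 21 2-[(2E,5S,6E,10E,14E)-5,16-dihydroxy-3,7,11,15-tetramethylhexadeca-2,6,10,14-tetraen-1-yl]-6-methylbenzene-1,4-diol (target)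
Conditions: TBAF (6 equiv), AcOH (6 equiv), degassed THF, 0 °C to rt, air-free work-up
Reagents that add atoms: none
Why: Buffered fluoride desilylation removes all four TBS groups in one operation without acid (which would cause chroman formation or allylic ionisation) and without free base (which would cause hydroquinone autoxidation).

**Compound list**
1 | (E)-geranylacetone | CC(C)=CCC/C(C)=C/CCC(C)=O | starting material
2 | (5E,9E)-11-hydroxy-6,10-dimethylundeca-5,9-dien-2-one | C/C(=C\CC/C(C)=C/CCC(C)=O)CO | intermediate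
3 | (5E,9E)-11-(TBS-oxy)-6,10-dimethylundeca-5,9-dien-2-one | C/C(=C\CC/C(C)=C/CCC(C)=O)CO[Si](C)(C)C(C)(C)C | intermediate
4 | (4E,8E)-10-(TBS-oxy)-5,9-dimethyldeca-4,8-dienoic acid | C/C(=C\CC/C(C)=C/CCC(=O)O)CO[Si](C)(C)C(C)(C)C | intermediate
5 | dimethyl (S)-malate (dimethyl L-malate) | COC(=O)[C@@H](O)CC(=O)OC | starting material
6 | dimethyl (S)-2-(TBS-oxy)butanedioate | COC(=O)[C@@H](O[Si](C)(C)C(C)(C)C)CC(=O)OC | intermediate
7 | methyl (S)-3-(TBS-oxy)-4-oxobutanoate | O=C[C@@H](O[Si](C)(C)C(C)(C)C)CC(=O)OC | intermediate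
8 | methyl (S)-5,5-dibromo-3-(TBS-oxy)pent-4-enoate | BrC(Br)=C[C@@H](O[Si](C)(C)C(C)(C)C)CC(=O)OC | intermediate
9 | N-phthalimidoyl ester (NHPI ester) of acid 4 | C/C(=C\CC/C(C)=C/CCC(=O)ON1C(=O)c2ccccc2C1=O)CO[Si](C)(C)C(C)(C)C | intermediate (not isolated)
10 | methyl (3S,4Z,8E,12E)-5-bromo-3,14-bis(TBS-oxy)-9,13-dimethyltetradeca-4,8,12-trienoate | C/C(=C\CC/C(C)=C/CC/C(Br)=C/[C@@H](O[Si](C)(C)C(C)(C)C)CC(=O)OC)CO[Si](C)(C)C(C)(C)C | intermediate
11 | methyl (3S,4E,8E,12E)-3,14-bis(TBS-oxy)-5,9,13-trimethyltetradeca-4,8,12-trienoate | C/C(=C\CC/C(C)=C/CC/C(C)=C/[C@@H](O[Si](C)(C)C(C)(C)C)CC(=O)OC)CO[Si](C)(C)C(C)(C)C | intermediate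
12 | (3S,4E,8E,12E)-3,14-bis(TBS-oxy)-5,9,13-trimethyltetradeca-4,8,12-trienoic acid | C/C(=C\CC/C(C)=C/CC/C(C)=C/[C@@H](O[Si](C)(C)C(C)(C)C)CC(=O)O)CO[Si](C)(C)C(C)(C)C | intermediate
13 | 2,6-dimethylbenzene-1,4-diol | Cc1cc(O)cc(C)c1O | starting material
14 | 1,4-bis(TBS-oxy)-2,6-dimethylbenzene | Cc1cc(O[Si](C)(C)C(C)(C)C)cc(C)c1O[Si](C)(C)C(C)(C)C | intermediate
15 | 2-(bromomethyl)-1,4-bis(TBS-oxy)-6-methylbenzene | BrCc1cc(O[Si](C)(C)C(C)(C)C)cc(C)c1O[Si](C)(C)C(C)(C)C | intermediate
16 | 2-(but-2-yn-1-yl)-1,4-bis(TBS-oxy)-6-methylbenzene | CC#CCc1cc(O[Si](C)(C)C(C)(C)C)cc(C)c1O[Si](C)(C)C(C)(C)C | intermediate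
17 | (E)-alkenylzirconocene chloride from 16 (Zr on the methyl-bearing carbon, trans to CH2Ar) | C/C(=C\Cc1cc(O[Si](C)(C)C(C)(C)C)cc(C)c1O[Si](C)(C)C(C)(C)C)[Zr](Cl)(C1C=CC=C1)C1C=CC=C1 | intermediate (not isolated)
18 | 2-[(2E)-3-iodobut-2-en-1-yl]-1,4-bis(TBS-oxy)-6-methylbenzene | C/C(I)=C\Cc1cc(O[Si](C)(C)C(C)(C)C)cc(C)c1O[Si](C)(C)C(C)(C)C | intermediate
19 | N-phthalimidoyl ester (NHPI ester) of acid 12 | C/C(=C\CC/C(C)=C/CC/C(C)=C/[C@@H](O[Si](C)(C)C(C)(C)C)CC(=O)ON1C(=O)c2ccccc2C1=O)CO[Si](C)(C)C(C)(C)C | intermediate (not isolated)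
20 | tetra-TBS ether of the target (5'S, all-E) | C/C(=C\CC/C(C)=C/CC/C(C)=C/[C@@H](O[Si](C)(C)C(C)(C)C)C/C(C)=C/Cc1cc(O[Si](C)(C)C(C)(C)C)cc(C)c1O[Si](C)(C)C(C)(C)C)CO[Si](C)(C)C(C)(C)C | intermediate
21 | 2-[(2E,5S,6E,10E,14E)-5,16-dihydroxy-3,7,11,15-tetramethylhexadeca-2,6,10,14-tetraen-1-yl]-6-methylbenzene-1,4-diol | C/C(=C\CC/C(C)=C/CC/C(C)=C/[C@@H](O)C/C(C)=C/Cc1cc(O)cc(C)c1O)CO | target

**Step count**
- Total: 15 steps.
- Longest linear sequence: 8 steps. It runs 5 → 21 via steps 4–9, 14 and 15, and equally 1 → 21 via steps 1–3, 7–9, 14 and 15. The arene branch is 6 steps long.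

**Three steps most likely to fail**

Step 7 (the proposed new step). Possible failures are double alkylation, hydrodebromination, loss of HBr to a bromoalkyne or alkyne through an α-bromoalkenyl-nickel species, and eroded trans-selectivity.
- The fallback sets out from acid 4 and dibromide 8 and returns at bromide 10. It replaces the radical cross-electrophile coupling with a two-electron coupling of a preformed organometallic.
- Acid 4 is converted with DCC and N-hydroxypyridine-2-thione into the Barton ester F1.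
- Photolysis of the Barton ester with CHI3 gives the primary homoallylic iodide F2.
- Zinc dust/LiCl in THF inserts to give the alkylzinc iodide F3.
- PdCl2(DPEphos) then couples the zinc reagent with 8 in the established trans-selective Negishi mono-alkylation to give 10.

Step 14. The C4' radical is homoallylic to C6'=C7'. It can close 3-exo and reopen as the more stable α-silyloxy radical, which amounts to a 1,2-vinyl shift. In addition, the activated ester 19 can lose TBSOH by E1cB.
- The fallback sets out from ester 11 and benzylic bromide 15 and returns at 20. It avoids any radical next to C5' by keeping the ester carbon as C3' and moving the disconnection to C1'–C2'.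
- DIBAL-H at −78 °C reduces 11 to the β-silyloxy aldehyde F8.
- The Ohira–Bestmann reagent (K2CO3, MeOH, 0 °C) converts the aldehyde into the terminal alkyne F9.
- Zr-catalysed Negishi carboalumination (Me3Al, Cp2ZrCl2, CH2Cl2) gives the (E)-alkenylalane F10.
- Pd(PPh3)4 couples the alane in the same flask with 15 to give 20. Steps 9, 12 and 13 then become unnecessary.

Step 11. The electron-rich bis(silyloxy)arene may undergo ionic ring bromination, or bromination of both methyl groups.
- The fallback sets out from 13 and returns at 16. It deactivates the ring first and uses a neutral C–C coupling.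
- Ac2O/pyridine gives the diacetate F4.
- NBS/AIBN in PhCF3 gives the bromomethyl diacetate F5.
- Stille coupling with tributyl(prop-1-ynyl)stannane under Pd(PPh3)4 gives the butynyl diacetate F6.
- Degassed K2CO3/MeOH gives the butynylhydroquinone F7.
- TBSCl/imidazole then gives 16.

**Further compounds**
F1 | step 7 | Barton ester (2-thioxopyridin-1(2H)-yl ester) of acid 4 | C/C(=C\CC/C(C)=C/CCC(=O)ON1C=CC=CC1=S)CO[Si](C)(C)C(C)(C)C
F2 | step 7 | tert-butyl{[(2E,6E)-9-iodo-2,6-dimethylnona-2,6-dien-1-yl]oxy}dimethylsilane | C/C(=C\CC/C(C)=C/CCI)CO[Si](C)(C)C(C)(C)C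
F3 | step 7 | [(3E,7E)-9-(TBS-oxy)-4,8-dimethylnona-3,7-dien-1-yl]zinc iodide | C/C(=C\CC/C(C)=C/CC[Zn]I)CO[Si](C)(C)C(C)(C)C
F4 | step 11 | 2,6-dimethyl-1,4-phenylene diacetate | Cc1cc(OC(C)=O)cc(C)c1OC(C)=O
F5 | step 11 | 2-(bromomethyl)-6-methyl-1,4-phenylene diacetate | BrCc1cc(OC(C)=O)cc(C)c1OC(C)=O
F6 | step 11 | 2-(but-2-yn-1-yl)-6-methyl-1,4-phenylene diacetate | CC#CCc1cc(OC(C)=O)cc(C)c1OC(C)=O
F7 | step 11 | 2-(but-2-yn-1-yl)-6-methylbenzene-1,4-diol | CC#CCc1cc(O)cc(C)c1O
F8 | step 14 | (3S,4E,8E,12E)-3,14-bis(TBS-oxy)-5,9,13-trimethyltetradeca-4,8,12-trienal | C/C(=C\CC/C(C)=C/CC/C(C)=C/[C@@H](O[Si](C)(C)C(C)(C)C)CC=O)CO[Si](C)(C)C(C)(C)C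
F9 | step 14 | (4S,5E,9E,13E)-4,15-bis(TBS-oxy)-6,10,14-trimethylpentadeca-5,9,13-trien-1-yne | C/C(=C\CC/C(C)=C/CC/C(C)=C/[C@@H](O[Si](C)(C)C(C)(C)C)CC#C)CO[Si](C)(C)C(C)(C)C
F10 | step 14 | (E)-alkenyl(dimethyl)alane from carboalumination of F9 | C/C(=C\CC/C(C)=C/CC/C(C)=C/[C@@H](O[Si](C)(C)C(C)(C)C)C/C(C)=C/[Al](C)C)CO[Si](C)(C)C(C)(C)C
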